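**Retrosynthetic overview**
1. The plan rests on one feature of the flavonol. The C4a–C8a bond shared by rings A and C is read as the C5=C6 double bond of a monocyclic 3-oxygenated 4-pyranone (ring C). The other ring A atoms C5, C6, C7 and C8, with oxygen on C5 and C7, are read as the four-carbon chain of acetoacetate.
2. The key disconnection cuts C8–C8a and C4a–C5. Ring A is annulated onto a 2-aryl-3-benzyloxy-5-bromo-4-pyranone with the bis-silyl diene of methyl acetoacetate, and the bromine on the future C4a leaves as HBr, so no external oxidant is needed.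
3. The bromopyranone comes from 3-hydroxy-4-pyranone by C2 bromination, O-benzylation, C5 bromination and a C2-selective Suzuki–Miyaura coupling with a 3,4-bis(allyloxy)phenylboronate made from 4-bromocatechol. Both brominations are done before the allyl ethers and the electron-rich ring B are present.
4. The end game is benzylation of O5 and O7, allyl removal, bis-sulfation of the freed catechol, and hydrogenolysis of the three benzyl ethers.
5. Ring order: ring C is purchased, ring B is attached by cross-coupling, and ring A is built last.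

Key step: step 9

Remark on locants: pyranone locants are used for the monocyclic precursors, whose C5 and C6 become C4a and C8a. Flavone locants are used for the new bonds.
Remark on the sulfates: the two sulfated compounds are drawn as free hydrogen sulfates, as the target is. They would be handled as triethylammonium salts, and the acid form would be released only at the very end by cold cation exchange.
Remark on stereochemistry: the target has no stereocentre. The silyl enol ethers are used as E/Z mixtures, and the sp3 intermediates of the key step are racemic and transient.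

Step 1
Reactants: 1 3-hydroxy-4H-pyran-4-one
Product: 2 2-bromo-3-hydroxy-4H-pyran-4-one
Conditions: NBS (1.0 equiv), MeCN, 0 °C → rt
Reagents that add atoms: N-bromosuccinimide, O=C1CCC(=O)N1Br
Why: Electrophilic halogenation of the enolic 3-hydroxy-4-pyranone should take place at C2, the carbon ortho to the hydroxyl and the site at which this ring class also undergoes Mannich and aldol reactions.

Step 2
Reactants: 2 2-bromo-3-hydroxy-4H-pyran-4-one
Product: 3 3-(benzyloxy)-2-bromo-4H-pyran-4-one
Conditions: BnBr (1.1 equiv), K2CO3 (1.5 equiv), acetone, 50 °C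
Reagents that add atoms: benzyl bromide, BrCc1ccccc1
Why: Williamson etherification of the acidic enolic hydroxyl needs only a carbonate base, which is too poor a nucleophile to displace the vinylogous acyl bromide at C2.

Step 3
Reactants: 3 3-(benzyloxy)-2-bromo-4H-pyran-4-one
Product: 4 3-(benzyloxy)-2,5-dibromo-4H-pyran-4-one
Conditions: NBS (1.1 equiv), MeCN, 60 °C, dark
Reagents that add atoms: N-bromosuccinimide, O=C1CCC(=O)N1Br
Why: This is the electrophilic α-halogenation of a 4-pyranone, in which C5, the β-carbon of the O1–C6=C5 enol ether, is the only nucleophilic carbon left once C2 is blocked and O3 is capped, and running it here keeps NBS away from the allyl ethers and ring B.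

Step 4
Reactants: 5 4-bromocatechol
Product: 6 1,2-bis(allyloxy)-4-bromobenzene
Conditions: allyl bromide (2.5 equiv), K2CO3 (3 equiv), acetone, reflux
Reagents that add atoms: allyl bromide, C=CCBr
Why: Double Williamson etherification of a catechol with a reactive allylic halide is routine, and the aryl bromide is inert to it.

Step 5
Reactants: 6 1,2-bis(allyloxy)-4-bromobenzene
Product: 8 2-[3,4-bis(allyloxy)phenyl]-4,4,5,5-tetramethyl-1,3,2-dioxaborolane, via aryllithium 7 (not isolated)
Conditions: n-BuLi (1.05 equiv), THF, −78 °C, 20 min; iPrOBpin (1.3 equiv), −78 °C → rt; H2O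
Reagents that add atoms: 2-isopropoxy-4,4,5,5-tetramethyl-1,3,2-dioxaborolane, CC(C)OB1OC(C)(C)C(C)(C)O1; n-butyllithium, [Li]CCCC (lithium of 7 only)
Why: Bromine–lithium exchange at −78 °C is much faster than any attack of n-BuLi on aryl allyl ethers, and trapping the aryllithium with the borate ester avoids a palladium-catalysed borylation in the presence of the allyl groups.

Step 6
Reactants: 4 3-(benzyloxy)-2,5-dibromo-4H-pyran-4-one; 8 2-[3,4-bis(allyloxy)phenyl]-4,4,5,5-tetramethyl-1,3,2-dioxaborolane
Product: 9 3-(benzyloxy)-2-[3,4-bis(allyloxy)phenyl]-5-bromo-4H-pyran-4-one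
Conditions: 8 (1.0 equiv), PdCl2(dppf) (3 mol %), K3PO4 (2 equiv), 1,4-dioxane with a little H2O, 50 °C
Reagents that add atoms: none
Why: In this Suzuki–Miyaura coupling zerovalent palladium should insert first into C2–Br, a vinylogous acyl bromide at the enone β-carbon next to O1, rather than into the α-bromoenone C5–Br bond (the β-before-α order shown by 2,3-dibromoindenone and 3,4-dibromofuran-2(5H)-one), while one equivalent of boronate, mild heating and the absence of a soft nucleophile spare the second bromide and the aryl allyl ethers.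

Step 7
Reactants: 10 methyl acetoacetate
Product: 11 methyl 3-(trimethylsilyloxy)but-2-enoate
Conditions: Me3SiCl (1.3 equiv), Et3N (1.5 equiv), pentane, rt
Reagents that add atoms: chlorotrimethylsilane, C[Si](C)(C)Cl
Why: O-silylation of the enol of a β-keto ester with Me3SiCl and Et3N is the standard silyl enol ether formation for this substrate class.

Step 8
Reactants: 11 methyl 3-(trimethylsilyloxy)but-2-enoate
Product: 13 1-methoxy-1,3-bis(trimethylsilyloxy)buta-1,3-diene, via lithium dienolate 12 (not isolated)
Conditions: LiN(iPr)2 (commercial solution, 1.1 equiv), THF, −78 °C; Me3SiCl (1.3 equiv), −78 °C → rt; non-aqueous work-up (pentane, filtration)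
Reagents that add atoms: chlorotrimethylsilane, C[Si](C)(C)Cl; lithium diisopropylamide, [Li]N(C(C)C)C(C)C (lithium of 12 only)
Why: Kinetic γ-deprotonation of the silyloxycrotonate followed by O-silylation of the ester dienolate is the established preparation of 1,3-bis(silyloxy)dienes.

Step 9
Reactants: 9 3-(benzyloxy)-2-[3,4-bis(allyloxy)phenyl]-5-bromo-4H-pyran-4-one; 13 1-methoxy-1,3-bis(trimethylsilyloxy)buta-1,3-diene
Product: 17 3-(benzyloxy)-2-[3,4-bis(allyloxy)phenyl]-5,7-dihydroxy-4H-chromen-4-one, via siloxypyrylium triflate 14 (not isolated), via 2H-pyran adduct 15 (not isolated), via 4a-bromo diketone 16 (not isolated)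
Conditions: Me3SiOTf (2.0 equiv), CH2Cl2, 0 °C → rt, 1 h; 13 (1.8 equiv), −78 °C → rt, 12 h; iPr2NEt (5 equiv), rt → 40 °C; 1 M HCl, THF, rt
Reagents that add atoms: trimethylsilyl trifluoromethanesulfonate, C[Si](C)(C)OS(=O)(=O)C(F)(F)F (its atoms stand in 14 and 15 only, none in 17)
Why: Proposed new method: Me3SiOTf silylates the C4 carbonyl oxygen of 9 to the 4-siloxypyrylium salt 14, the CH2 terminus of 13 adds to pyranone C6, the only unsubstituted position next to O1 (new C8–C8a bond), and the O-silylated ester cation so formed, or the ester of 15 once re-silylated, is attacked by pyranone C5 of the bromo silyl enol ether in a Mukaiyama-type Claisen condensation (new C4a–C5 bond, Me3SiOMe expelled) to give 16. Ring A closes in the 6-(enolexo)-exo-trig mode, and the three-atom tether lets the ester carbon reach no nucleophilic carbon other than pyranone C5. iPr2NEt together with the Me3SiOTf still present should enolsilylate 16 to a 5,7-bis(siloxy)cyclohexadiene and remove HBr across C4a–C8a, so that the bromine supplies the oxidation level of the arene, and the acidic work-up frees the two phenols. The closest known reactions are the silyl-triflate-mediated addition of 1,3-bis(silyloxy)dienes to C2 of chromones, the tandem additions of siloxydienes to 4-siloxybenzopyrylium salts that fuse a carbocycle onto C2–C3, and the annulation of haloquinones by ketene-acetal dienes with loss of hydrogen halide, but none of them has been run on a monocyclic 5-halo-4-pyranone or ends in acylation by an ester. C8a (in 15 and 16) and C4a (in 16) are transient racemic stereocentres that vanish on aromatisation, so no control element is needed, and if a cis ring fusion holds H and Br syn, C8a can epimerise through reversible oxa-Michael opening of the O1–C8a bond before an anti elimination. The step needs attack at pyranone C6 and not at C2, which the aryl group secures by blocking C2 and stabilising it by conjugation, and it needs the diene to react at its terminal carbon, which is the normal behaviour of bis-silyl dienes toward oxocarbenium-type electrophiles.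

Step 10
Reactants: 17 3-(benzyloxy)-2-[3,4-bis(allyloxy)phenyl]-5,7-dihydroxy-4H-chromen-4-one
Product: 18 3,5,7-tris(benzyloxy)-2-[3,4-bis(allyloxy)phenyl]-4H-chromen-4-one
Conditions: BnBr (3 equiv), K2CO3 (4 equiv), DMF, 70 °C
Reagents that add atoms: benzyl bromide, BrCc1ccccc1
Why: In this Williamson etherification the 7-hydroxyl reacts readily and the chelated 5-hydroxyl follows with excess halide and heat, as in the perbenzylation of 5-hydroxyflavones, while the allyl and benzyl ethers already present are inert.

Step 11
Reactants: 18 3,5,7-tris(benzyloxy)-2-[3,4-bis(allyloxy)phenyl]-4H-chromen-4-one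
Product: 19 3,5,7-tris(benzyloxy)-2-(3,4-dihydroxyphenyl)-4H-chromen-4-one
Conditions: Pd(PPh3)4 (5 mol %), morpholine (10 equiv), THF, rt, argon
Reagents that add atoms: none
Why: In this Tsuji–Trost allyl transfer zerovalent palladium ionises the aryl allyl ethers to π-allyl complexes and phenoxides, morpholine captures the allyl groups, and the benzyl ethers are not touched.

Step 12
Reactants: 19 3,5,7-tris(benzyloxy)-2-(3,4-dihydroxyphenyl)-4H-chromen-4-one
Product: 20 4-[3,5,7-tris(benzyloxy)-4-oxo-4H-chromen-2-yl]-1,2-phenylene bis(hydrogen sulfate)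
Conditions: SO3·NMe3 (12 equiv), Et3N (20 equiv), MeCN, 90 °C, sealed tube; isolated as the bis(triethylammonium) salt
Reagents that add atoms: sulfur trioxide–trimethylamine complex, C[N+](C)(C)S(=O)(=O)[O-]
Why: O-sulfation of phenols with an amine–SO3 complex can only reach the two catechol hydroxyls, the sole free OH groups, and the large excess of reagent with heating is the known way to force a second sulfate next to the first.

Step 13
Reactants: 20 4-[3,5,7-tris(benzyloxy)-4-oxo-4H-chromen-2-yl]-1,2-phenylene bis(hydrogen sulfate)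
Product: 21 4-(3,5,7-trihydroxy-4-oxo-4H-chromen-2-yl)-1,2-phenylene bis(hydrogen sulfate) (quercetin 3',4'-disulfate)
Conditions: H2 (1 atm), Pd/C (10 wt %), MeOH/THF, trace Et3N, rt; Dowex 50W (H+ form), H2O, 0 °C, immediate freeze-drying
Reagents that add atoms: none
Why: Hydrogenolysis of benzyl ethers over Pd/C leaves aryl sulfate salts and the flavonol C2=C3 bond intact under neutral conditions, and the cold cation exchange then gives the protonated form that is drawn.

**Compound list**
1 | 3-hydroxy-4H-pyran-4-one | O=c1ccocc1O | starting material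
2 | 2-bromo-3-hydroxy-4H-pyran-4-one | O=c1ccoc(Br)c1O | intermediate
3 | 3-(benzyloxy)-2-bromo-4H-pyran-4-one | O=c1ccoc(Br)c1OCc1ccccc1 | intermediate
4 | 3-(benzyloxy)-2,5-dibromo-4H-pyran-4-one | O=c1c(Br)coc(Br)c1OCc1ccccc1 | intermediate
5 | 4-bromocatechol | Oc1ccc(Br)cc1O | starting material
6 | 1,2-bis(allyloxy)-4-bromobenzene | C=CCOc1ccc(Br)cc1OCC=C | intermediate
7 | [3,4-bis(allyloxy)phenyl]lithium (not isolated) | [Li]c1ccc(OCC=C)c(OCC=C)c1 | intermediate
8 | 2-[3,4-bis(allyloxy)phenyl]-4,4,5,5-tetramethyl-1,3,2-dioxaborolane | CC1(C)OB(OC1(C)C)c1ccc(OCC=C)c(OCC=C)c1 | intermediate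
9 | 3-(benzyloxy)-2-[3,4-bis(allyloxy)phenyl]-5-bromo-4H-pyran-4-one | O=c1c(Br)coc(-c2ccc(OCC=C)c(OCC=C)c2)c1OCc1ccccc1 | intermediate
10 | methyl acetoacetate | COC(=O)CC(C)=O | starting material
11 | methyl 3-(trimethylsilyloxy)but-2-enoate (E/Z mixture) | COC(=O)C=C(C)O[Si](C)(C)C | intermediate
12 | lithium 1-methoxy-3-(trimethylsilyloxy)buta-1,3-dien-1-olate (not isolated) | C=C(O[Si](C)(C)C)C=C(OC)O[Li] | intermediate
13 | 1-methoxy-1,3-bis(trimethylsilyloxy)buta-1,3-diene (E/Z mixture) | C=C(O[Si](C)(C)C)C=C(OC)O[Si](C)(C)C | intermediate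
14 | 3-(benzyloxy)-2-[3,4-bis(allyloxy)phenyl]-5-bromo-4-(trimethylsilyloxy)pyrylium trifluoromethanesulfonate (not isolated) | C[Si](C)(C)Oc1c(Br)c[o+]c(-c2ccc(OCC=C)c(OCC=C)c2)c1OCc1ccccc1.[O-]S(=O)(=O)C(F)(F)F | intermediate
15 | methyl 4-{5-(benzyloxy)-6-[3,4-bis(allyloxy)phenyl]-3-bromo-4-(trimethylsilyloxy)-2H-pyran-2-yl}-3-(trimethylsilyloxy)but-2-enoate (racemic, not isolated) | COC(=O)C=C(CC1OC(-c2ccc(OCC=C)c(OCC=C)c2)=C(OCc2ccccc2)C(O[Si](C)(C)C)=C1Br)O[Si](C)(C)C | intermediate
16 | 3-(benzyloxy)-2-[3,4-bis(allyloxy)phenyl]-4a-bromo-7-(trimethylsilyloxy)-8,8a-dihydro-4H-chromene-4,5(4aH)-dione (racemic, ring fusion undefined, not isolated) | O=C1C=C(O[Si](C)(C)C)CC2OC(-c3ccc(OCC=C)c(OCC=C)c3)=C(OCc3ccccc3)C(=O)C12Br | intermediate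
17 | 3-(benzyloxy)-2-[3,4-bis(allyloxy)phenyl]-5,7-dihydroxy-4H-chromen-4-one | O=c1c(OCc2ccccc2)c(-c2ccc(OCC=C)c(OCC=C)c2)oc2cc(O)cc(O)c12 | intermediate
18 | 3,5,7-tris(benzyloxy)-2-[3,4-bis(allyloxy)phenyl]-4H-chromen-4-one | O=c1c(OCc2ccccc2)c(-c2ccc(OCC=C)c(OCC=C)c2)oc2cc(OCc3ccccc3)cc(OCc3ccccc3)c12 | intermediate
19 | 3,5,7-tris(benzyloxy)-2-(3,4-dihydroxyphenyl)-4H-chromen-4-one | O=c1c(OCc2ccccc2)c(-c2ccc(O)c(O)c2)oc2cc(OCc3ccccc3)cc(OCc3ccccc3)c12 | intermediate
20 | 4-[3,5,7-tris(benzyloxy)-4-oxo-4H-chromen-2-yl]-1,2-phenylene bis(hydrogen sulfate) | O=c1c(OCc2ccccc2)c(-c2ccc(OS(=O)(=O)O)c(OS(=O)(=O)O)c2)oc2cc(OCc3ccccc3)cc(OCc3ccccc3)c12 | intermediate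
21 | 4-(3,5,7-trihydroxy-4-oxo-4H-chromen-2-yl)-1,2-phenylene bis(hydrogen sulfate) (quercetin 3',4'-disulfate) | O=c1c(O)c(-c2ccc(OS(=O)(=O)O)c(OS(=O)(=O)O)c2)oc2cc(O)cc(O)c12 | target

**Total step count:** 13
**Longest linear sequence:** 9 steps (1, 2, 3, 6, 9, 10, 11, 12, 13)

**Steps most likely to fail**

Step 9 (annulation).
- After the first C–C bond, the silylated ester cation may shed its silyl group faster than the hindered, bromine-deactivated enol ether can attack it. The sequence would then stop at the open adduct.
- On contact with base, the freed β-keto ester may alkylate itself at the bromine-bearing carbon in a five-membered closure.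
- The bromine may also be taken off by halophilic attack, after which the pyran ring opens by retro-oxa-Michael reaction.
- HBr loss from a cis-fused bicycle may be slow.

The fallback uses known chemistry only. It buys ring A and builds ring C, sets out from 6 and rejoins the route at 18. Bromide 6 is lithiated to 7 as in step 5 and formylated with DMF to 3,4-bis(allyloxy)benzaldehyde F1. Claisen–Schmidt condensation of F1 with commercial 1-[2,4-bis(benzyloxy)-6-hydroxyphenyl]ethan-1-one (KOH, EtOH, rt) gives (E)-1-[2,4-bis(benzyloxy)-6-hydroxyphenyl]-3-[3,4-bis(allyloxy)phenyl]prop-2-en-1-one F2. Algar–Flynn–Oyamada oxidation (H2O2, NaOH, MeOH/THF, 0 °C) leaves the isolated allyl double bonds alone and is run cold to hold back the aurone pathway known for 6'-alkoxychalcones. It gives 2-[3,4-bis(allyloxy)phenyl]-5,7-bis(benzyloxy)-3-hydroxy-4H-chromen-4-one F3. Benzylation of the 3-hydroxyl of F3 (BnBr, K2CO3, DMF) gives 18.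

Step 6 (site-selective coupling).
- Insertion into the C5–Br bond, or into both C–Br bonds, may compete.
- Aqueous base may displace the C2 bromide.
- Zerovalent palladium may ionise an allyl ether.

The fallback removes the need for site selection by changing the order of events. It sets out from 3 and comes back at 9. Monobromide 3 is coupled with 8 (PdCl2(dppf), K3PO4, 1,4-dioxane, 60 °C) to give 3-(benzyloxy)-2-[3,4-bis(allyloxy)phenyl]-4H-pyran-4-one F4. F4 is then brominated at C5 with NBS (1.0 equiv, DMF, dark, rt) to give 9. The competition between C5 and ring B or the allyl groups then has to be managed by stoichiometry.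

Step 12 (bis-sulfation).
- The second sulfation next to the first sulfate anion may stall through charge repulsion, so that monosulfates accumulate.
- Sulfate may be lost on handling.

The fallback installs neutral, protected sulfate diesters. It sets out from 19 and comes back at 20. Catechol 19 is treated with 2,2,2-trichloroethyl chlorosulfate (Et3N, DMAP, THF, 0 °C → rt) to give 4-[3,5,7-tris(benzyloxy)-4-oxo-4H-chromen-2-yl]-1,2-phenylene bis(2,2,2-trichloroethyl) bis(sulfate) F5, which can be purified on silica. Reductive removal of the trichloroethyl groups (Zn dust, HCO2NH4, MeOH, rt) spares the benzyl ethers and gives 20 as its ammonium salt.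

**Further compounds**
F1 | step 9 | 3,4-bis(allyloxy)benzaldehyde | O=Cc1ccc(OCC=C)c(OCC=C)c1
F2 | step 9 | (E)-1-[2,4-bis(benzyloxy)-6-hydroxyphenyl]-3-[3,4-bis(allyloxy)phenyl]prop-2-en-1-one | O=C(/C=C/c1ccc(OCC=C)c(OCC=C)c1)c1c(O)cc(OCc2ccccc2)cc1OCc1ccccc1
F3 | step 9 | 2-[3,4-bis(allyloxy)phenyl]-5,7-bis(benzyloxy)-3-hydroxy-4H-chromen-4-one | O=c1c(O)c(-c2ccc(OCC=C)c(OCC=C)c2)oc2cc(OCc3ccccc3)cc(OCc3ccccc3)c12
F4 | step 6 | 3-(benzyloxy)-2-[3,4-bis(allyloxy)phenyl]-4H-pyran-4-one | O=c1ccoc(-c2ccc(OCC=C)c(OCC=C)c2)c1OCc1ccccc1
F5 | step 12 | 4-[3,5,7-tris(benzyloxy)-4-oxo-4H-chromen-2-yl]-1,2-phenylene bis(2,2,2-trichloroethyl) bis(sulfate) | O=c1c(OCc2ccccc2)c(-c2ccc(OS(=O)(=O)OCC(Cl)(Cl)Cl)c(OS(=O)(=O)OCC(Cl)(Cl)Cl)c2)oc2cc(OCc3ccccc3)cc(OCc3ccccc3)c12
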